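**Retrosynthetic overview**

1. The C3 ester is taken apart into the C3 alcohol, a (Z)-4-bromo-3-methylbut-2-enoyl unit (Z geometry taken from the ring of 4-methylfuran-2(5H)-one) and angelate introduced by carboxylate alkylation; the C9 enol OH is carried as a MOM ether.
2. C3–OH and C4–H come from one syn hydroboration of a C3=C4 alkene anti to the C14 methyl; the C7=C11 isopropylidene comes from acetone (aldol, dehydration) after C6=C7 is saturated.
3. Key disconnection C4–C5: the bicyclic (R)-trienone comes from a flat, achiral phenol with a (Z)-alkenyl iodide tether by Pd-catalysed enantioselective dearomative cyclisation, which closes ring A and creates quaternary C5.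
4. Enabling feature: ring B (C5–C10) is a para-dearomatised catechol. C8=O lies para to quaternary C5 (which carries C14), and C9–O sits on the neighbouring enol carbon of C9=C10, so ring B plus C14 and C1 is 3,4-dimethylcatechol; C6H2–C7(=C11) is the aldol equivalent of the dienone C6=C7 bond.
5. Ring order: ring B is present from the start as the benzene ring of 2,3-dimethylphenol (ortho-oxygenation, then lateral lithiation and alkylation with (Z)-1-bromo-3-iodobut-2-ene); ring A is the last ring, closed in step 8.

Key step: step 8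

Remark on numbering: atom numbers in the text are eremophilane numbers (ring A = C1–C5 and C10; ring B = C5–C10; C11–C13 = isopropylidene; C14 = methyl on C5; C15 = methyl on C4); compound names use systematic numbering.
Assumption: the sense of induction in step 8 is not predicted; the ligand enantiomer that delivers (R)-14 is used, and the five numbered starting materials are taken as purchased.

**Route**

Step 1
Reactants: 1 2,3-dimethylphenol
Product: 2 1-(methoxymethoxy)-2,3-dimethylbenzene
Conditions: NaH, MOMCl, THF, 0 °C → rt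
Reagents that add atoms: chloromethyl methyl ether (MOMCl), COCCl
Why: Williamson O-alkylation of the sodium phenoxide (MOM protection); the MOM ether later directs both lithiations and ends as the protecting group of the C9 oxygen.

Step 2
Reactants: 2 1-(methoxymethoxy)-2,3-dimethylbenzene
Product: 5 2-(methoxymethoxy)-3,4-dimethylphenol, via aryllithium 3 (not isolated), via dimethyl arylboronate 4 (not isolated)
Conditions: n-BuLi, TMEDA, Et2O, 0 °C → rt; B(OMe)3, −78 °C → rt; AcOH, 30% H2O2, 0 °C → rt
Reagents that add atoms: hydrogen peroxide, OO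
Why: Directed ortho-metalation: the MOM ether directs n-BuLi to the single free ortho C–H (ring deprotonation is kinetically preferred to attack on the flanking methyl), and borylation with oxidative aryl shift from boron to oxygen installs the second catechol oxygen (the future C8 carbonyl oxygen).

Step 3
Reactants: 5 2-(methoxymethoxy)-3,4-dimethylphenol
Product: 6 triisopropyl[2-(methoxymethoxy)-3,4-dimethylphenoxy]silane
Conditions: TIPSCl, imidazole, DMF, rt
Reagents that add atoms: chlorotriisopropylsilane (TIPSCl), CC(C)[Si](Cl)(C(C)C)C(C)C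
Why: Standard silylation of the phenol; the bulky, non-coordinating TIPS ether should survive s-BuLi and shield its own ortho C–H from metalation.

Step 4
Reactants: 7 but-2-yn-1-ol
Product: 9 (Z)-3-iodobut-2-en-1-ol, via cyclic alkenylalanate 8 (not isolated)
Conditions: Red-Al, THF, 0 °C → rt; I2, −78 → 0 °C
Reagents that add atoms: iodine, II
Why: Hydroxyl-directed trans-hydroalumination of the propargylic alcohol places Al on C3 cis to the CH2O arm in a five-membered alanate, and iodinolysis with retention gives the (Z)-iodoalkene.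

Step 5
Reactants: 9 (Z)-3-iodobut-2-en-1-ol
Product: 10 (Z)-1-bromo-3-iodobut-2-ene
Conditions: CBr4, PPh3, CH2Cl2, 0 °C
Reagents that add atoms: carbon tetrabromide, BrC(Br)(Br)Br
Why: Appel bromination of the primary allylic alcohol under neutral conditions that leave the alkenyl iodide and the alkene geometry untouched.

Step 6
Reactants: 6 triisopropyl[2-(methoxymethoxy)-3,4-dimethylphenoxy]silane; 10 (Z)-1-bromo-3-iodobut-2-ene
Product: 12 triisopropyl{3-[(Z)-4-iodopent-3-en-1-yl]-2-(methoxymethoxy)-4-methylphenoxy}silane, via benzylic lithium 11 (not isolated)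
Conditions: s-BuLi, TMEDA, THF, −78 °C; then 10, −78 → −20 °C
Reagents that add atoms: none
Why: Lateral (benzylic) lithiation directed by the MOM ether, whose two ring ortho positions are both substituted so that only the flanking methyl is in reach (the other methyl has no ortho donor), followed by SN2 alkylation at the primary allylic bromide; SN2′ attack at the iodine-bearing alkene carbon is disfavoured.

Step 7
Reactants: 12 triisopropyl{3-[(Z)-4-iodopent-3-en-1-yl]-2-(methoxymethoxy)-4-methylphenoxy}silane
Product: 13 3-[(Z)-4-iodopent-3-en-1-yl]-2-(methoxymethoxy)-4-methylphenol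
Conditions: TBAF, THF, 0 °C
Reagents that add atoms: none
Why: Fluoride cleavage of the aryl silyl ether; the MOM ether and the alkenyl iodide are inert to TBAF.

Step 8
Reactants: 13 3-[(Z)-4-iodopent-3-en-1-yl]-2-(methoxymethoxy)-4-methylphenol
Product: 14 (R)-1-(methoxymethoxy)-4a,5-dimethyl-7,8-dihydronaphthalen-2(4aH)-one
Conditions: [Pd(cinnamyl)Cl]2 (2.5 mol %), P-chiral dihydrobenzooxaphosphole monophosphine (AntPhos/BI-DIME type, 6 mol %), K2CO3, toluene, 90 °C
Reagents that add atoms: none
Why: Oxidative addition of Pd(0) to the (Z)-alkenyl iodide gives an alkenyl–Pd(II) species, the potassium phenoxide binds palladium through its para carbon C5 (a vinylogous enolate), and reductive elimination from the seven-membered palladacycle forges C4–C5 and leaves ring B as the 2-alkoxycyclohexa-2,5-dienone. The closest known reaction type is the Pd-catalysed enantioselective dearomative cyclisation of 4-substituted phenols that carry an aryl or alkenyl halide on a two-carbon tether at C3, which gives fused dienones with an all-carbon quaternary centre. Ring A closes in the Ar2-6 sense (six-membered, exo with respect to the C5=C6 bond of the phenoxide, which ends up outside the new ring). The only new stereocentre, C5, is set by the P-chiral ligand, which differentiates the two faces of the planar phenoxide in the C–C bond-forming event. The step needs C- over O-alkenylation and para over ortho attack: O8 cannot reach the alkenyl–Pd carbon through the tether, C9 is blocked by OMOM and C7 is out of reach, and the (Z) geometry holds palladium cis to the tether so that only C5 is within bonding distance. The C14 methyl on C5 blocks rearomatisation, so the dienone is the end point, and the C3=C4 bond left in ring A is the handle for the two remaining stereocentres.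

Step 9
Reactants: 14 (R)-1-(methoxymethoxy)-4a,5-dimethyl-7,8-dihydronaphthalen-2(4aH)-one
Product: 15 (R)-1-(methoxymethoxy)-4a,5-dimethyl-4,4a,7,8-tetrahydronaphthalen-2(3H)-one
Conditions: H2 (1 atm), RhCl(PPh3)3 (5 mol %), benzene/EtOH, rt
Reagents that add atoms: none
Why: Homogeneous hydrogenation with Wilkinson's catalyst is selective for the unhindered cis-disubstituted C6=C7 bond of the cross-conjugated dienone, as in the reduction of steroidal 1,4-dien-3-ones to 4-en-3-ones, and should leave the trisubstituted C3=C4 and tetrasubstituted C9=C10 bonds intact.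

Step 10
Reactants: 15 (R)-1-(methoxymethoxy)-4a,5-dimethyl-4,4a,7,8-tetrahydronaphthalen-2(3H)-one; 16 acetone
Product: 18 (4aR)-3-(2-hydroxypropan-2-yl)-1-(methoxymethoxy)-4a,5-dimethyl-4,4a,7,8-tetrahydronaphthalen-2(3H)-one (mixture of C3 epimers), via lithium enolate 17 (not isolated)
Conditions: LDA, THF, −78 °C; acetone, −78 °C; AcOH quench
Reagents that add atoms: none
Why: Kinetic deprotonation of the enone at its only α-CH2 (C7) gives the cross-conjugated lithium enolate, which undergoes aldol addition to acetone; the new C7 stereocentre forms as a mixture and is erased in the next step.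

Step 11
Reactants: 18 (4aR)-3-(2-hydroxypropan-2-yl)-1-(methoxymethoxy)-4a,5-dimethyl-4,4a,7,8-tetrahydronaphthalen-2(3H)-one
Product: 20 (R)-1-(methoxymethoxy)-4a,5-dimethyl-3-(propan-2-ylidene)-4,4a,7,8-tetrahydronaphthalen-2(3H)-one, via tertiary mesylate 19 (not isolated)
Conditions: MsCl, Et3N, CH2Cl2, 0 °C; then DBU, 0 °C → rt
Reagents that add atoms: none
Why: Mesylation of the tertiary alcohol via sulfene and E1cB elimination through the C7 enolate complete the aldol condensation and give the conjugated, tetrasubstituted isopropylidene.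

Step 12
Reactants: 20 (R)-1-(methoxymethoxy)-4a,5-dimethyl-3-(propan-2-ylidene)-4,4a,7,8-tetrahydronaphthalen-2(3H)-one
Product: 22 (4aR,5R,6R)-6-hydroxy-1-(methoxymethoxy)-4a,5-dimethyl-3-(propan-2-ylidene)-4,4a,5,6,7,8-hexahydronaphthalen-2(3H)-one, via secondary alkylborane 21 (not isolated)
Conditions: BH3·THF (1.1 equiv), THF, −20 → 0 °C; then 30% H2O2, pH 7 phosphate buffer, 0 °C → rt
Reagents that add atoms: hydrogen peroxide, OO
Why: Brown hydroboration–oxidation: borane adds syn and anti-Markovnikov (B to C3, H to C4) to the electron-rich C3=C4 bond from the face opposite the pseudo-axial C14 methyl on the adjacent quaternary C5, which sets C3–O trans to C15 and C15 cis to C14 in one event (oxidation with retention); the hindered, cross-conjugated C8 carbonyl between two tetrasubstituted alkenes is expected to react more slowly than the alkene with one equivalent of borane.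

Step 13
Reactants: 23 4-methylfuran-2(5H)-one
Product: 25 (Z)-4-bromo-3-methylbut-2-enoyl chloride (used crude), via trimethylsilyl ester 24 (not isolated)
Conditions: TMSBr, ZnBr2 (cat.), CH2Cl2, 40 °C; evaporate; (COCl)2, DMF (cat.), CH2Cl2, 0 °C → rt
Reagents that add atoms: bromotrimethylsilane, C[Si](C)(C)Br; oxalyl chloride, O=C(Cl)C(Cl)=O
Why: Silyl-assisted SN2 opening of the butenolide at its allylic O–CH2 carbon by bromide (halosilane lactone cleavage) keeps the ring-enforced cis relation of CH2 and carbonyl, hence the (Z) alkene, and the silyl ester is converted into the acid chloride under neutral conditions.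

Step 14
Reactants: 22 (4aR,5R,6R)-6-hydroxy-1-(methoxymethoxy)-4a,5-dimethyl-3-(propan-2-ylidene)-4,4a,5,6,7,8-hexahydronaphthalen-2(3H)-one; 25 (Z)-4-bromo-3-methylbut-2-enoyl chloride
Product: 26 (1R,2R,8aR)-5-(methoxymethoxy)-1,8a-dimethyl-6-oxo-7-(propan-2-ylidene)-1,2,3,4,6,7,8,8a-octahydronaphthalen-2-yl (Z)-4-bromo-3-methylbut-2-enoate
Conditions: pyridine, DMAP (10 mol %), CH2Cl2, 0 °C → rt
Reagents that add atoms: none
Why: Acylation of the equatorial secondary C3 alcohol with the acid chloride under mild pyridine/DMAP conditions; no stereocentre is touched, and a γ-bromide in place of a γ-hydroxyl prevents re-lactonisation of the acyl unit.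

Step 15
Reactants: 26 (1R,2R,8aR)-5-(methoxymethoxy)-1,8a-dimethyl-6-oxo-7-(propan-2-ylidene)-1,2,3,4,6,7,8,8a-octahydronaphthalen-2-yl (Z)-4-bromo-3-methylbut-2-enoate; 27 angelic acid, (Z)-2-methylbut-2-enoic acid
Product: 29 (1R,2R,8aR)-5-(methoxymethoxy)-1,8a-dimethyl-6-oxo-7-(propan-2-ylidene)-1,2,3,4,6,7,8,8a-octahydronaphthalen-2-yl (Z)-3-methyl-4-{[(Z)-2-methylbut-2-enoyl]oxy}but-2-enoate, via caesium angelate 28 (not isolated)
Conditions: Cs2CO3, DMF, rt
Reagents that add atoms: none
Why: SN2 displacement of the primary allylic bromide by caesium angelate (carboxylate alkylation) forms the angelate ester without activating angelic acid, which avoids (Z)→(E) isomerisation to the tiglate.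

Step 16
Reactants: 29 (1R,2R,8aR)-5-(methoxymethoxy)-1,8a-dimethyl-6-oxo-7-(propan-2-ylidene)-1,2,3,4,6,7,8,8a-octahydronaphthalen-2-yl (Z)-3-methyl-4-{[(Z)-2-methylbut-2-enoyl]oxy}but-2-enoate
Product: 30 (1R,2R,8aR)-5-hydroxy-1,8a-dimethyl-6-oxo-7-(propan-2-ylidene)-1,2,3,4,6,7,8,8a-octahydronaphthalen-2-yl (Z)-3-methyl-4-{[(Z)-2-methylbut-2-enoyl]oxy}but-2-enoate (CNP0228871.1)
Conditions: TFA/CH2Cl2/H2O (10:89:1), 0 °C
Reagents that add atoms: none
Why: Acidolysis of the MOM enol ether (acetal cleavage) releases the diosphenol, the stable enol form of the C8/C9 α-diketone; the esters, the isopropylidene enone and both (Z) alkenes should tolerate cold TFA.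

**Compound list**

1 | 2,3-dimethylphenol | Cc1cccc(O)c1C | starting material
2 | 1-(methoxymethoxy)-2,3-dimethylbenzene | COCOc1cccc(C)c1C | intermediate
3 | [2-(methoxymethoxy)-3,4-dimethylphenyl]lithium | [Li]c1ccc(C)c(C)c1OCOC | intermediate
4 | dimethyl [2-(methoxymethoxy)-3,4-dimethylphenyl]boronate | COB(OC)c1ccc(C)c(C)c1OCOC | intermediate
5 | 2-(methoxymethoxy)-3,4-dimethylphenol | Oc1ccc(C)c(C)c1OCOC | intermediate
6 | triisopropyl[2-(methoxymethoxy)-3,4-dimethylphenoxy]silane | CC(C)[Si](Oc1ccc(C)c(C)c1OCOC)(C(C)C)C(C)C | intermediate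
7 | but-2-yn-1-ol | CC#CCO | starting material
8 | sodium cyclic alkenylalanate (Al on C3 and O of the butenol, two 2-methoxyethoxy ligands) | CC1=CCO[Al-]1(OCCOC)OCCOC.[Na+] | intermediate
9 | (Z)-3-iodobut-2-en-1-ol | C/C(I)=C/CO | intermediate
10 | (Z)-1-bromo-3-iodobut-2-ene | C/C(I)=C/CBr | intermediate
11 | {[2-(methoxymethoxy)-6-methyl-3-(triisopropylsilyloxy)phenyl]methyl}lithium | [Li]Cc1c(C)ccc(O[Si](C(C)C)(C(C)C)C(C)C)c1OCOC | intermediate
12 | triisopropyl{3-[(Z)-4-iodopent-3-en-1-yl]-2-(methoxymethoxy)-4-methylphenoxy}silane | C/C(I)=C/CCc1c(C)ccc(O[Si](C(C)C)(C(C)C)C(C)C)c1OCOC | intermediate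
13 | 3-[(Z)-4-iodopent-3-en-1-yl]-2-(methoxymethoxy)-4-methylphenol | C/C(I)=C/CCc1c(C)ccc(O)c1OCOC | intermediate
14 | (R)-1-(methoxymethoxy)-4a,5-dimethyl-7,8-dihydronaphthalen-2(4aH)-one | CC1=CCCC2=C(OCOC)C(=O)C=C[C@]12C | intermediate
15 | (R)-1-(methoxymethoxy)-4a,5-dimethyl-4,4a,7,8-tetrahydronaphthalen-2(3H)-one | CC1=CCCC2=C(OCOC)C(=O)CC[C@]12C | intermediate
16 | acetone | CC(C)=O | starting material
17 | lithium enolate of 15 (C7=C8–OLi) | CC1=CCCC2=C(OCOC)C(O[Li])=CC[C@]12C | intermediate
18 | (4aR)-3-(2-hydroxypropan-2-yl)-1-(methoxymethoxy)-4a,5-dimethyl-4,4a,7,8-tetrahydronaphthalen-2(3H)-one | CC1=CCCC2=C(OCOC)C(=O)C(C(C)(C)O)C[C@]12C | intermediate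
19 | methanesulfonate of the tertiary alcohol of 18 | CC1=CCCC2=C(OCOC)C(=O)C(C(C)(C)OS(C)(=O)=O)C[C@]12C | intermediate
20 | (R)-1-(methoxymethoxy)-4a,5-dimethyl-3-(propan-2-ylidene)-4,4a,7,8-tetrahydronaphthalen-2(3H)-one | CC1=CCCC2=C(OCOC)C(=O)C(=C(C)C)C[C@]12C | intermediate
21 | C3-borane from 20 (BH2 in place of the hydroxyl of 22, same configuration) | B[C@@H]1CCC2=C(OCOC)C(=O)C(=C(C)C)C[C@]2(C)[C@H]1C | intermediate
22 | (4aR,5R,6R)-6-hydroxy-1-(methoxymethoxy)-4a,5-dimethyl-3-(propan-2-ylidene)-4,4a,5,6,7,8-hexahydronaphthalen-2(3H)-one | O[C@@H]1CCC2=C(OCOC)C(=O)C(=C(C)C)C[C@]2(C)[C@H]1C | intermediate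
23 | 4-methylfuran-2(5H)-one | CC1=CC(=O)OC1 | starting material
24 | trimethylsilyl (Z)-4-bromo-3-methylbut-2-enoate | BrC/C(C)=C\C(=O)O[Si](C)(C)C | intermediate
25 | (Z)-4-bromo-3-methylbut-2-enoyl chloride | BrC/C(C)=C\C(Cl)=O | intermediate
26 | (1R,2R,8aR)-5-(methoxymethoxy)-1,8a-dimethyl-6-oxo-7-(propan-2-ylidene)-1,2,3,4,6,7,8,8a-octahydronaphthalen-2-yl (Z)-4-bromo-3-methylbut-2-enoate | BrC/C(C)=C\C(=O)O[C@@H]1CCC2=C(OCOC)C(=O)C(=C(C)C)C[C@]2(C)[C@H]1C | intermediate
27 | angelic acid, (Z)-2-methylbut-2-enoic acid | C/C=C(/C)C(=O)O | starting material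
28 | caesium (Z)-2-methylbut-2-enoate | C/C=C(/C)C(=O)[O-].[Cs+] | intermediate
29 | MOM ether of the target at the C9 enol oxygen | C/C=C(/C)C(=O)OC/C(C)=C\C(=O)O[C@@H]1CCC2=C(OCOC)C(=O)C(=C(C)C)C[C@]2(C)[C@H]1C | intermediate
30 | CNP0228871.1 | C/C=C(/C)C(=O)OC/C(C)=C\C(=O)O[C@@H]1CCC2=C(O)C(=O)C(=C(C)C)C[C@]2(C)[C@H]1C | target

**Count and risks**

Total step count: 16. Longest linear sequence: 13 steps (1, 2, 3, 6, 7, 8, 9, 10, 11, 12, 14, 15, 16).

Steps most likely to fail:

Step 8. The ligand may not discriminate the two faces of the phenoxide well enough at C5, or turnover may be lost to protodeiodination. Fallback: the route sets out from 13 and moves enantiocontrol from the catalyst to a separation. The same ring closure is run with an achiral phosphine (Pd(OAc)2, PPh3, K2CO3, toluene, 90 °C) to give the racemic dienone, rac-1-(methoxymethoxy)-4a,5-dimethyl-7,8-dihydronaphthalen-2(4aH)-one F1. F1 is resolved by preparative chromatography on a chiral stationary phase; the (S)-enantiomer F2 is set aside and the (R)-enantiomer is 14, where the route is rejoined.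

Step 12. Borane may reduce the C8 carbonyl in competition with hydroboration of C3=C4, and the allylic alcohol so formed would expose the tetrasubstituted alkenes to further hydroboration. Fallback: the route sets out from 20 and replaces hydroboration by epoxidation and radical reductive opening. mCPBA (NaHCO3, CH2Cl2, 0 °C) should attack only the electron-rich C3=C4 bond, anti to C14, to give the 3α,4α-epoxide F3. Cp2TiCl (from Cp2TiCl2 and Mn) with 1,4-cyclohexadiene in THF then opens the epoxide homolytically at the tertiary C4–O bond; hydrogen-atom delivery to the C4 radical anti to C14 gives 22, where the route is rejoined.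

Step 14 (with step 13 before it). The γ-bromo enoyl chloride may lose its (Z) geometry or deconjugate through a vinylketene on contact with base, or the acyl unit may revert to the butenolide. Fallback: the route sets out from 22 and builds the side-chain alkene on the substrate. Alcohol 22 is esterified (DCC, DMAP, CH2Cl2) with [bis(2,2,2-trifluoroethoxy)phosphoryl]acetic acid to give the phosphonoacetate of 22 F4. Separately, caesium angelate 28 is alkylated with chloroacetone (DMF, rt) to give 2-oxopropyl (Z)-2-methylbut-2-enoate F5. A (Z)-selective Horner–Wadsworth–Emmons reaction of the Still–Gennari type (KHMDS, 18-crown-6, THF, −78 °C) between F4 and F5 places CH2O cis to the ester carbonyl and gives 29, where the route is rejoined; steps 13–15 are bypassed.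

Further compounds
F1 | step 8 | rac-1-(methoxymethoxy)-4a,5-dimethyl-7,8-dihydronaphthalen-2(4aH)-one | CC1=CCCC2=C(OCOC)C(=O)C=CC12C
F2 | step 8 | (S)-1-(methoxymethoxy)-4a,5-dimethyl-7,8-dihydronaphthalen-2(4aH)-one | CC1=CCCC2=C(OCOC)C(=O)C=C[C@@]12C
F3 | step 12 | 3α,4α-epoxide of 20 (oxirane across C3–C4, anti to C14) | O1[C@@H]2CCC3=C(OCOC)C(=O)C(=C(C)C)C[C@]3(C)[C@]12C
F4 | step 14 | [bis(2,2,2-trifluoroethoxy)phosphoryl]acetate of 22 | O=C(CP(=O)(OCC(F)(F)F)OCC(F)(F)F)O[C@@H]1CCC2=C(OCOC)C(=O)C(=C(C)C)C[C@]2(C)[C@H]1C
F5 | step 14 | 2-oxopropyl (Z)-2-methylbut-2-enoate | C/C=C(/C)C(=O)OCC(C)=O
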